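**Retrosynthetic overview**
1. Target 7 ⇒ eightfold ortho-bromination and fourfold O-demethylation ⇒ tetra-anisyl diacylpyrrole 5.
2. 5 ⇒ cut both N–C2 and N–C5 bonds: an oxidative [4+1] of ammonia onto the two α-carbons of 1,6-diketone 2 (the key step).
3. 2 ⇒ cut C3–C4: reductive β,β-hydrodimerisation of 4,4'-dimethoxychalcone 1, which brings in all four aryl groups.
4. Ring order: the pyrrole is the only ring formed (step 2); the four benzene rings are carried through intact.

Assumption: the target (polycitone B) has no stereocentre and is achiral, so no enantiocontrol is needed; 4,4'-dimethoxychalcone is taken as a bought catalogue compound.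

**Step 1**
Reactants: 1 (E)-4,4'-dimethoxychalcone (two molecules)
Product: 2 1,3,4,6-tetrakis(4-methoxyphenyl)hexane-1,6-dione (meso/(±) mixture, used as such)
Conditions: Zn dust (3 equiv), AcOH/H2O 9:1, 0.5 M, 60 °C
Reagents that add atoms: none
Why: Reductive hydrodimerisation of an enone: one-electron reduction of the protonated chalcone gives a β-centred allylic radical that couples tail-to-tail at the β-carbons (favoured by high concentration), and the resulting bis-enol tautomerises to the 1,6-diketone; the two new stereocentres (C3, C4) are not controlled and need not be, since both are erased in step 2.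

**Step 2**
Reactants: 2 1,3,4,6-tetrakis(4-methoxyphenyl)hexane-1,6-dione
Product: 5 [3,4-bis(4-methoxyphenyl)-1H-pyrrole-2,5-diyl]bis[(4-methoxyphenyl)methanone], via dibromo diketone 3 (not isolated), via diaroylpyrrolidine 4 (not isolated)
Conditions: CuBr2 (4.4 equiv), EtOAc/CHCl3 1:1, reflux; then NH3 (7 M in MeOH, 15 equiv), O2 (1 atm), 0 → 40 °C; aq. EDTA work-up
Reagents that add atoms: ammonia, N
Why: Proposed new method: a copper-bromide relay oxidative [4+1] aza-annulation in which CuBr2 first brominates both ArCO–CH2 positions through the enols (leaving CuBr), ammonia then forms both C–N bonds by intermolecular SN2 followed by 5-exo-tet SN2 on the two α-bromo ketones to give pyrrolidine 4, and the copper, reoxidised by O2 to a Cu(II) ammine and chelated by the N,O α-amino-ketone units of 4, removes the two captodative α-C–H/N–H pairs in turn (1-pyrroline, enamine tautomer, 2H-pyrrole, 1H-pyrrole) with aromatisation as driving force; ammonia is admitted only after both α-carbons carry bromine so that a free α-amino ketone never faces an unactivated ketone five atoms away (which would lead to a pyridine), bromine rather than iodine is used so that any stray ring halogenation ortho to OMe lands on a position that carries Br in the target, and the closest known reaction types are copper(II) bromide α-bromination/α-amination of ketones via α-bromo ketones and Cu/O2 dehydrogenation of α-hydroxy and α-amino ketones; all sp3 stereocentres of 2–4 vanish here.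

**Step 3**
Reactants: 5 [3,4-bis(4-methoxyphenyl)-1H-pyrrole-2,5-diyl]bis[(4-methoxyphenyl)methanone]
Product: 6 [3,4-bis(4-hydroxyphenyl)-1H-pyrrole-2,5-diyl]bis[(4-hydroxyphenyl)methanone]
Conditions: BBr3 (8 equiv), CH2Cl2, −78 °C → rt; then ice-water
Reagents that add atoms: none
Why: Lewis-acid aryl methyl ether cleavage (bromide attacks the O-complexed methyl group by SN2), with excess reagent to cover coordination to the two ketones and the pyrrole, which are otherwise inert to BBr3.

**Step 4**
Reactants: 6 [3,4-bis(4-hydroxyphenyl)-1H-pyrrole-2,5-diyl]bis[(4-hydroxyphenyl)methanone]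
Product: 7 [3,4-bis(3,5-dibromo-4-hydroxyphenyl)-1H-pyrrole-2,5-diyl]bis[(3,5-dibromo-4-hydroxyphenyl)methanone] (target, CNP0269782.0)
Conditions: Br2 (8.4 equiv), AcOH/1,4-dioxane 1:1, 15 °C → rt; aq. NaHSO3 quench
Reagents that add atoms: bromine, BrBr
Why: Electrophilic aromatic bromination directed ortho to each phenolic OH (all para positions are blocked, giving exactly two sites per ring and eight in total), while the pyrrole has no free carbon and its nitrogen is deactivated by two acyl groups, any N–Br being cleaved by the bisulfite quench.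

**Compound list**
1 | (E)-1,3-bis(4-methoxyphenyl)prop-2-en-1-one (4,4'-dimethoxychalcone) | COc1ccc(/C=C/C(=O)c2ccc(OC)cc2)cc1 | starting material
2 | 1,3,4,6-tetrakis(4-methoxyphenyl)hexane-1,6-dione (meso/(±) mixture, stereocentres undefined) | COc1ccc(cc1)C(=O)CC(c1ccc(OC)cc1)C(c1ccc(OC)cc1)CC(=O)c1ccc(OC)cc1 | intermediate
3 | 2,5-dibromo-1,3,4,6-tetrakis(4-methoxyphenyl)hexane-1,6-dione (diastereomer mixture, not isolated) | COc1ccc(cc1)C(=O)C(Br)C(c1ccc(OC)cc1)C(c1ccc(OC)cc1)C(Br)C(=O)c1ccc(OC)cc1 | intermediate
4 | [3,4-bis(4-methoxyphenyl)pyrrolidine-2,5-diyl]bis[(4-methoxyphenyl)methanone] (diastereomer mixture, not isolated) | COc1ccc(cc1)C(=O)C1NC(C(=O)c2ccc(OC)cc2)C(c2ccc(OC)cc2)C1c1ccc(OC)cc1 | intermediate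
5 | [3,4-bis(4-methoxyphenyl)-1H-pyrrole-2,5-diyl]bis[(4-methoxyphenyl)methanone] | COc1ccc(cc1)C(=O)c1[nH]c(C(=O)c2ccc(OC)cc2)c(-c2ccc(OC)cc2)c1-c1ccc(OC)cc1 | intermediate
6 | [3,4-bis(4-hydroxyphenyl)-1H-pyrrole-2,5-diyl]bis[(4-hydroxyphenyl)methanone] | O=C(c1ccc(O)cc1)c1[nH]c(C(=O)c2ccc(O)cc2)c(-c2ccc(O)cc2)c1-c1ccc(O)cc1 | intermediate
7 | [3,4-bis(3,5-dibromo-4-hydroxyphenyl)-1H-pyrrole-2,5-diyl]bis[(3,5-dibromo-4-hydroxyphenyl)methanone] (achiral) | O=C(c1cc(Br)c(O)c(Br)c1)c1[nH]c(C(=O)c2cc(Br)c(O)c(Br)c2)c(-c2cc(Br)c(O)c(Br)c2)c1-c1cc(Br)c(O)c(Br)c1 | target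

**Totals**
Total step count: 4. Longest linear sequence: 4 steps (1 → 2 → 5 → 6 → 7).

**Three steps most likely to fail**

Step 2 (proposed new step, highest risk). The hindered, β-branched α-bromo ketones may eliminate HBr instead of being displaced, or the aerobic copper dehydrogenation of 4 may stall. The fallback uses known chemistry and a different C–N logic, carbonyl condensation instead of halide displacement. It sets out from 2: Riley oxidation of both ArCO–CH2 groups (SeO2, 2.2 equiv, 1,4-dioxane/H2O, reflux) gives 1,3,4,6-tetrakis(4-methoxyphenyl)hexane-1,2,5,6-tetrone F2. Its two inner carbonyls form a 1,4-diketone, so Paal–Knorr condensation with NH4OAc in AcOH at 80 °C closes the pyrrole with no separate dehydrogenation. It comes back to the route at 5.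

Step 1. Protonation of the radical intermediate can give the monomeric dihydrochalcone, and the electron-rich chalcone is harder to reduce. The fallback replaces the protic reduction by an aprotic reductive silylation. It sets out from 1: Mg turnings and TMSCl in DMF (0 °C → rt) O-silylate the radical anion, and the silyloxyallyl radicals dimerise at the β-carbons to give 1,3,4,6-tetrakis(4-methoxyphenyl)-1,6-bis(trimethylsilyloxy)hexa-1,5-diene F1. No proton source is present for simple reduction and no free enolate for aldol ring closure. Hydrolysis with 1 M HCl/THF returns to the route at 2.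

Step 4. The sparingly soluble tetraphenol 6 may brominate incompletely or be over-oxidised by free Br2. The fallback generates the electrophile slowly in the flask and never isolates 6. It sets out from 5: BBr3 demethylation as in step 3 is quenched with MeOH, then DMSO (8.5 equiv; 48% HBr added if needed) is added and the mixture warmed to 40–60 °C. DMSO oxidises the liberated HBr to Br2 at a rate and stoichiometry set by the sulfoxide, and the eight ortho positions are brominated as they become available. It comes back to the route at 7; 6 forms in the flask only, so no new compound arises (F0).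

**Further compounds**
F1 | step 1 | 1,3,4,6-tetrakis(4-methoxyphenyl)-1,6-bis(trimethylsilyloxy)hexa-1,5-diene (E/Z and meso/(±) mixture) | COc1ccc(cc1)C(O[Si](C)(C)C)=CC(c1ccc(OC)cc1)C(c1ccc(OC)cc1)C=C(O[Si](C)(C)C)c1ccc(OC)cc1
F2 | step 2 | 1,3,4,6-tetrakis(4-methoxyphenyl)hexane-1,2,5,6-tetrone (diastereomer mixture) | COc1ccc(cc1)C(=O)C(=O)C(c1ccc(OC)cc1)C(c1ccc(OC)cc1)C(=O)C(=O)c1ccc(OC)cc1
F0 | step 4 | none | none
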